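**Retrosynthetic overview**
The plan rests on the two E-trisubstituted alkenes of the chain, C7=C8 and C12=C13, each a methyl-bearing carbon (C8, C13) between two CH2 groups: each is written by syn-methylmetalation of a terminal alkyne and cross-coupling at the metalated CH carbon.
Late disconnections: stearoyl–O (acylation); O–C21 of the butenolide (closure on a C21 boronate with retention, which fixes the E C20=C21 alkene); C21–C22 (Negishi coupling of a 1-iodo-1-alkenylboronate with a β-zincated β-alkoxyacrylate).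
Chain disconnections: C6–C7 and C8–C9 (key step: enyne 14, trimethylaluminium, 3-(2-iodoethyl)furan); C11–C12 and C13–C14 (first iteration); C13–C15 (acetylide alkylation).
C18 (S) is C3 of (S)-citronellol and is never touched; citronellol C1 and C2 become C21 and C20 by an aldehyde-to-alkyne conversion.
Rings: the furan ring is bought with 3-bromofuran; the butenolide ring (O, C21, C22, C23, C24) is the only ring made and closes in step 20.

Key step: step 11

Remark: atoms are numbered furan C1–C4, chain C5–C20, butenolide C21–C24, methyls C9 (on C8), C14 (on C13), C19 (on C18) and C25 (on C23). The target is taken as drawn, with C18 S and the exocyclic C20=C21 alkene E (C18 trans to the ring oxygen, cis to C22), and the six starting materials are taken as commercial.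

**Step 1**
Reactants: 1 (S)-citronellol
Product: 2 tert-butyl{[(3S)-3,7-dimethyloct-6-en-1-yl]oxy}dimethylsilane
Conditions: TBSCl, imidazole, DMF, rt
Reagents that add atoms: tert-butyldimethylsilyl chloride, CC(C)(C)[Si](C)(C)Cl
Why: Imidazole-promoted silylation of the primary alcohol; the stereocentre (later C18) is remote and untouched.

**Step 2**
Reactants: 2 tert-butyl{[(3S)-3,7-dimethyloct-6-en-1-yl]oxy}dimethylsilane
Product: 4 (4S)-6-{[tert-butyl(dimethyl)silyl]oxy}-4-methylhexan-1-ol, via ozonide 3 (not isolated)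
Conditions: O3, CH2Cl2, −78 °C; then NaBH4, MeOH, −78 °C → rt
Reagents that add atoms: ozone, [O-][O+]=O
Why: Reductive ozonolysis cleaves the only C=C bond and NaBH4 reduces the ozonide to the primary alcohol (C15–OH), leaving silyl ether and stereocentre alone.

**Step 3**
Reactants: 4 (4S)-6-{[tert-butyl(dimethyl)silyl]oxy}-4-methylhexan-1-ol
Product: 5 (4S)-6-{[tert-butyl(dimethyl)silyl]oxy}-4-methylhexyl 4-methylbenzenesulfonate
Conditions: TsCl, Et3N, DMAP (cat.), CH2Cl2, 0 °C → rt
Reagents that add atoms: 4-methylbenzenesulfonyl chloride, Cc1ccc(cc1)S(=O)(=O)Cl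
Why: Sulfonylation of the primary alcohol turns C15 into an SN2 electrophile.

**Step 4**
Reactants: 5 (4S)-6-{[tert-butyl(dimethyl)silyl]oxy}-4-methylhexyl 4-methylbenzenesulfonate
Product: 6 tert-butyldimethyl{[(3S)-3-methyloct-7-yn-1-yl]oxy}silane
Conditions: LiC≡CH·H2NCH2CH2NH2, DMSO, 0 °C → rt
Reagents that add atoms: lithium acetylide–ethylenediamine complex, [Li]C#C.NCCN
Why: SN2 alkylation of lithium acetylide by the primary tosylate installs the terminal alkyne C13≡C12 without touching the silyl ether.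

**Step 5**
Reactants: 6 tert-butyldimethyl{[(3S)-3-methyloct-7-yn-1-yl]oxy}silane; 7 trimethylaluminium
Product: 9 tert-butyl{[(3S,7E)-8-iodo-3,7-dimethyloct-7-en-1-yl]oxy}dimethylsilane, via alkenylalane 8 (not isolated)
Conditions: Me3Al, Cp2ZrCl2 (cat.), CH2Cl2, 0 °C → rt; then I2, THF, −30 → 0 °C
Reagents that add atoms: iodine, II
Why: Zirconium-catalysed syn-methylalumination (Negishi carboalumination) puts methyl C14 on the internal carbon C13 and aluminium on C12, and iodinolysis of the C–Al bond with retention should give the E-iodide.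

**Step 6**
Reactants: 10 4-(trimethylsilyl)but-3-yn-1-ol
Product: 11 (4-iodobut-1-yn-1-yl)trimethylsilane
Conditions: I2, PPh3, imidazole, CH2Cl2, 0 °C → rt
Reagents that add atoms: iodine, II
Why: Appel-type iodination of the primary alcohol by SN2 on the alkoxyphosphonium ion.

**Step 7**
Reactants: 9 tert-butyl{[(3S,7E)-8-iodo-3,7-dimethyloct-7-en-1-yl]oxy}dimethylsilane; 11 (4-iodobut-1-yn-1-yl)trimethylsilane
Product: 13 tert-butyl{[(3S,7E)-3,7-dimethyl-12-(trimethylsilyl)dodec-7-en-11-yn-1-yl]oxy}dimethylsilane, via alkylzinc iodide 12 (not isolated)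
Conditions: 11, Zn dust, LiCl, THF, 35 °C; then 9, Pd(PPh3)4 (cat.), THF, rt → 45 °C
Reagents that add atoms: none
Why: Zinc inserts into the primary C–I bond and the alkylzinc iodide couples with the alkenyl iodide under zerovalent palladium catalysis (Negishi coupling) with retention of the E geometry, forming C11–C12.

**Step 8**
Reactants: 13 tert-butyl{[(3S,7E)-3,7-dimethyl-12-(trimethylsilyl)dodec-7-en-11-yn-1-yl]oxy}dimethylsilane
Product: 14 tert-butyl{[(3S,7E)-3,7-dimethyldodec-7-en-11-yn-1-yl]oxy}dimethylsilane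
Conditions: K2CO3 (cat.), MeOH, rt
Reagents that add atoms: none
Why: Carbonate-catalysed methanolysis cleaves the C(sp)–Si bond selectively, freeing the terminal alkyne C8≡C7 while the O-silyl ether stays.

**Step 9**
Reactants: 15 3-bromofuran
Product: 17 2-(furan-3-yl)ethan-1-ol, via furan-3-yllithium 16 (not isolated)
Conditions: n-BuLi, THF, −78 °C; then oxirane, BF3·OEt2, −78 °C
Reagents that add atoms: oxirane, C1CO1
Why: Bromine–lithium exchange at −78 °C gives 3-lithiofuran, which opens the BF3-activated epoxide before it can isomerise to the 2-lithio isomer.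

**Step 10**
Reactants: 17 2-(furan-3-yl)ethan-1-ol
Product: 18 3-(2-iodoethyl)furan
Conditions: I2, PPh3, imidazole, CH2Cl2, 0 °C, dark
Reagents that add atoms: iodine, II
Why: Appel-type iodination under neutral conditions that the furan tolerates; the iodide is used soon after it is made.

**Step 11**
Reactants: 14 tert-butyl{[(3S,7E)-3,7-dimethyldodec-7-en-11-yn-1-yl]oxy}dimethylsilane; 7 trimethylaluminium; 18 3-(2-iodoethyl)furan
Product: 21 tert-butyl{[(3S,7E,11E)-14-(furan-3-yl)-3,7,11-trimethyltetradeca-7,11-dien-1-yl]oxy}dimethylsilane, via alkenylalane 19 (not isolated), via alkenylzinc chloride 20 (not isolated)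
Conditions: Me3Al, Cp2ZrCl2 (cat.), CH2Cl2, 0 °C → rt; volatiles removed in vacuo; ZnCl2, THF, 0 °C; then 18, Pd2(dba)3 (cat.), PCyp3, N-methylimidazole, THF/NMP, 60 °C
Reagents that add atoms: none
Why: Cp2ZrCl2 and Me3Al form a methylzirconium–aluminium species that adds methyl and metal syn across the terminal alkyne through a four-centre transition state, methyl to the internal carbon C8 and aluminium to the terminal carbon C7; ZnCl2 then exchanges aluminium for zinc with retention, and zerovalent palladium bearing PCyp3 inserts into the primary C–I bond of 18, takes the alkenyl group from zinc and forms C6–C7 by reductive elimination, again with retention. The closest known reaction types are the zirconium-catalysed carboalumination–cross-coupling of terminal alkynes and the Negishi coupling of alkenylzinc halides with unactivated primary alkyl iodides under palladium–trialkylphosphine catalysis. No ring closes and no stereocentre is made; C18 is remote and inert. The E geometry at C7=C8 follows from the syn addition (the C10 chain on C8 ends trans to aluminium and so trans to C6), and the regiochemistry from the preference of aluminium for the unhindered terminal carbon. Only the terminal alkyne reacts with the methylmetal reagent, the trisubstituted C12=C13 alkene and the silyl ether being inert, and the furan enters only after the carbometalation. The step needs alkenyl transfer to outrun β-hydride elimination of the 2-(furan-3-yl)ethylpalladium species and methyl transfer from residual methylaluminium, which the bulky electron-rich phosphine, N-methylimidazole and removal of excess Me3Al before the coupling should secure.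

**Step 12**
Reactants: 21 tert-butyl{[(3S,7E,11E)-14-(furan-3-yl)-3,7,11-trimethyltetradeca-7,11-dien-1-yl]oxy}dimethylsilane
Product: 22 (3S,7E,11E)-14-(furan-3-yl)-3,7,11-trimethyltetradeca-7,11-dien-1-ol
Conditions: Bu4NF, THF, 0 °C → rt
Reagents that add atoms: none
Why: Fluoride cleaves the O–Si bond; nothing else in the molecule responds to fluoride.

**Step 13**
Reactants: 22 (3S,7E,11E)-14-(furan-3-yl)-3,7,11-trimethyltetradeca-7,11-dien-1-ol
Product: 23 (3S,7E,11E)-14-(furan-3-yl)-3,7,11-trimethyltetradeca-7,11-dienal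
Conditions: Dess–Martin periodinane, NaHCO3, CH2Cl2, 0 °C → rt
Reagents that add atoms: none
Why: Buffered Dess–Martin oxidation gives the β-branched aldehyde, which has no α-stereocentre to epimerise, and spares the furan and the alkenes.

**Step 14**
Reactants: 23 (3S,7E,11E)-14-(furan-3-yl)-3,7,11-trimethyltetradeca-7,11-dienal
Product: 25 3-[(3E,7E,12S)-4,8,12-trimethyltetradeca-3,7-dien-13-yn-1-yl]furan, via alkenyl nonaflate 24 (not isolated)
Conditions: C4F9SO2F, phosphazene base P2-Et (2.2 equiv), DMF, −20 °C → rt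
Reagents that add atoms: none
Why: The phosphazene base enolises the aldehyde, O-sulfonylation gives the alkenyl nonaflate and a second equivalent of base eliminates nonaflate across C20–C21 (sulfonylation–elimination of an enolisable aldehyde to a terminal alkyne); the C18–H is not acidic enough to be removed, so the stereocentre should hold.

**Step 15**
Reactants: 25 3-[(3E,7E,12S)-4,8,12-trimethyltetradeca-3,7-dien-13-yn-1-yl]furan
Product: 27 3-[(3E,7E,12S)-14-iodo-4,8,12-trimethyltetradeca-3,7-dien-13-yn-1-yl]furan, via lithium acetylide 26 (not isolated)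
Conditions: n-BuLi (1.0 equiv), THF, −78 °C; then I2, THF, −78 °C
Reagents that add atoms: iodine, II
Why: The alkyne C–H is far more acidic than any furan C–H, and the acetylide is iodinated at −78 °C, where iodine leaves furan and alkenes alone.

**Step 16**
Reactants: 27 3-[(3E,7E,12S)-14-iodo-4,8,12-trimethyltetradeca-3,7-dien-13-yn-1-yl]furan
Product: 30 2-[(1Z,3S,7E,11E)-14-(furan-3-yl)-1-iodo-3,7,11-trimethyltetradeca-1,7,11-trien-1-yl]-4,4,5,5-tetramethyl-1,3,2-dioxaborolane, via alkenyldiisopinocampheylborane 28 (not isolated), via diethyl boronate 29 (not isolated)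
Conditions: (−)-Ipc2BH, THF, −25 → 0 °C; then MeCHO (excess), 0 → 40 °C; then pinacol, rt
Reagents that add atoms: (−)-diisopinocampheylborane, B([C@@H]1C[C@@H]2C[C@H]([C@H]1C)C2(C)C)[C@@H]1C[C@@H]2C[C@H]([C@H]1C)C2(C)C; pinacol, CC(C)(O)C(C)(C)O
Why: The bulky dialkylborane adds H and B syn across the iodoalkyne with boron on the iodine-bearing C21 (hydroboration of a 1-haloalkyne) and spares the trisubstituted alkenes and the furan, so iodine ends cis and boron trans to C18; acetaldehyde then expels both isopinocampheyl groups as α-pinene by a six-membered hydride transfer that forms no borate complex (hence no 1,2-shift onto the α-iodo carbon), and pinacol exchanges the ethoxy groups.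

**Step 17**
Reactants: 31 methyl propanoate
Product: 33 methyl (2E)-2-methyl-3-{[2-(trimethylsilyl)ethoxy]methoxy}prop-2-enoate, via sodium enolate 32 (not isolated)
Conditions: NaH, HCO2Me, THF, 0 °C → rt; then SEMCl, DMF, 0 °C
Reagents that add atoms: methyl formate, COC=O; 2-(trimethylsilyl)ethoxymethyl chloride, C[Si](C)(C)CCOCCl
Why: Crossed Claisen formylation gives the sodium formyl-ester enolate, which the hard chloromethyl ether alkylates on oxygen; the E enol ether (β-hydrogen cis to the ester) is expected as the main isomer and is purified by chromatography.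

**Step 18**
Reactants: 30 2-[(1Z,3S,7E,11E)-14-(furan-3-yl)-1-iodo-3,7,11-trimethyltetradeca-1,7,11-trien-1-yl]-4,4,5,5-tetramethyl-1,3,2-dioxaborolane; 33 methyl (2E)-2-methyl-3-{[2-(trimethylsilyl)ethoxy]methoxy}prop-2-enoate
Product: 36 methyl (2E,4Z,6S,10E,14E)-17-(furan-3-yl)-2,6,10,14-tetramethyl-4-(4,4,5,5-tetramethyl-1,3,2-dioxaborolan-2-yl)-3-{[2-(trimethylsilyl)ethoxy]methoxy}heptadeca-2,4,10,14-tetraenoate, via lithioacrylate 34 (not isolated), via zincated acrylate 35 (not isolated)
Conditions: 33, LiN(iPr)2, THF, −78 °C; ZnCl2, −78 → 0 °C; then 30, Pd(PtBu3)2 (cat.), THF, 0 °C → rt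
Reagents that add atoms: none
Why: LiN(iPr)2 removes the β-vinyl hydrogen held cis to the ester (ester-directed β-lithiation of a β-alkoxyacrylate), ZnCl2 gives the configurationally stable alkenylzinc, and Negishi coupling at the C–I bond of the 1-iodo-1-alkenylboronate (the boronate is inert without base) forms C21–C22 with retention at both carbons, so C22 ends cis to C18 and the ester cis to C21.

**Step 19**
Reactants: 36 methyl (2E,4Z,6S,10E,14E)-17-(furan-3-yl)-2,6,10,14-tetramethyl-4-(4,4,5,5-tetramethyl-1,3,2-dioxaborolan-2-yl)-3-{[2-(trimethylsilyl)ethoxy]methoxy}heptadeca-2,4,10,14-tetraenoate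
Product: 38 (2E,4Z,6S,10E,14E)-17-(furan-3-yl)-2,6,10,14-tetramethyl-4-(4,4,5,5-tetramethyl-1,3,2-dioxaborolan-2-yl)-3-{[2-(trimethylsilyl)ethoxy]methoxy}heptadeca-2,4,10,14-tetraenoic acid, via potassium carboxylate 37 (not isolated)
Conditions: KOSiMe3, THF, rt → 40 °C; then aq. H3PO4 to pH 4, 0 °C
Reagents that add atoms: none
Why: Anhydrous silanolate cleavage of the methyl ester gives the carboxylate without hydroxide or heat in water, so the acetal-type enol ether, the boronate and both alkene geometries should survive.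

**Step 20**
Reactants: 38 (2E,4Z,6S,10E,14E)-17-(furan-3-yl)-2,6,10,14-tetramethyl-4-(4,4,5,5-tetramethyl-1,3,2-dioxaborolan-2-yl)-3-{[2-(trimethylsilyl)ethoxy]methoxy}heptadeca-2,4,10,14-tetraenoic acid
Product: 39 (5E)-5-[(2S,6E,10E)-13-(furan-3-yl)-2,6,10-trimethyltrideca-6,10-dien-1-ylidene]-3-methyl-4-{[2-(trimethylsilyl)ethoxy]methoxy}furan-2(5H)-one
Conditions: Cu(OAc)2 (2 equiv), Et3N, 4 Å molecular sieves, MeCN, air, rt, dark
Reagents that add atoms: none
Why: Proposed new method: the boronate should transmetalate to divalent copper at C21, the carboxylate held cis on the C22=C23 alkene binds the same copper centre, and oxidation to trivalent copper by a second Cu(OAc)2 followed by C–O reductive elimination closes the five-membered ring onto C21 with retention, so the ring oxygen ends trans and C22 cis to C18 (E); the closest known reaction type is the stereoretentive intermolecular copper-promoted coupling of alkenylboronates with carboxylic acids to enol esters (Chan–Lam type).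

**Step 21**
Reactants: 39 (5E)-5-[(2S,6E,10E)-13-(furan-3-yl)-2,6,10-trimethyltrideca-6,10-dien-1-ylidene]-3-methyl-4-{[2-(trimethylsilyl)ethoxy]methoxy}furan-2(5H)-one
Product: 41 (5E)-5-[(2S,6E,10E)-13-(furan-3-yl)-2,6,10-trimethyltrideca-6,10-dien-1-ylidene]-4-hydroxy-3-methylfuran-2(5H)-one, via tetrabutylammonium tetronate 40 (not isolated)
Conditions: Bu4NF, THF, 0 °C → rt, dark; then aq. H3PO4 to pH 4
Reagents that add atoms: none
Why: Fluoride attacks silicon and the acetal fragments to ethene, formaldehyde and the tetronate, a carboxylate-like leaving group; the electron-rich tetronate anion resists conjugate addition, so the E alkene should not isomerise.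

**Step 22**
Reactants: 41 (5E)-5-[(2S,6E,10E)-13-(furan-3-yl)-2,6,10-trimethyltrideca-6,10-dien-1-ylidene]-4-hydroxy-3-methylfuran-2(5H)-one; 42 octadecanoyl chloride
Product: 43 (2E)-2-[(2S,6E,10E)-13-(furan-3-yl)-2,6,10-trimethyltrideca-6,10-dien-1-ylidene]-4-methyl-5-oxo-2,5-dihydrofuran-3-yl octadecanoate
Conditions: Et3N, CH2Cl2, −20 → 0 °C, dark
Reagents that add atoms: none
Why: O-acylation of the tetronate with the acid chloride occurs at the oxygen on C22 (C23 is blocked by its methyl), and no nucleophilic catalyst is used so that the E C20=C21 alkene is not isomerised by reversible conjugate addition.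

**Compound list**
1 | (S)-citronellol, (3S)-3,7-dimethyloct-6-en-1-ol | OCC[C@@H](C)CCC=C(C)C | starting material
2 | tert-butyl{[(3S)-3,7-dimethyloct-6-en-1-yl]oxy}dimethylsilane | CC(C)(C)[Si](C)(C)OCC[C@@H](C)CCC=C(C)C | intermediate
3 | tert-butyl{[(3S)-5-(5,5-dimethyl-1,2,4-trioxolan-3-yl)-3-methylpentyl]oxy}dimethylsilane (ozonide, mixed at the trioxolane carbon; not isolated) | CC(C)(C)[Si](C)(C)OCC[C@@H](C)CCC1OOC(C)(C)O1 | intermediate
4 | (4S)-6-{[tert-butyl(dimethyl)silyl]oxy}-4-methylhexan-1-ol | CC(C)(C)[Si](C)(C)OCC[C@@H](C)CCCO | intermediate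
5 | (4S)-6-{[tert-butyl(dimethyl)silyl]oxy}-4-methylhexyl 4-methylbenzenesulfonate | CC(C)(C)[Si](C)(C)OCC[C@@H](C)CCCOS(=O)(=O)c1ccc(C)cc1 | intermediate
6 | tert-butyldimethyl{[(3S)-3-methyloct-7-yn-1-yl]oxy}silane | CC(C)(C)[Si](C)(C)OCC[C@@H](C)CCCC#C | intermediate
7 | trimethylaluminium | C[Al](C)C | starting material
8 | [(1E,6S)-8-{[tert-butyl(dimethyl)silyl]oxy}-2,6-dimethyloct-1-en-1-yl]dimethylalumane (not isolated) | CC(C)(C)[Si](C)(C)OCC[C@@H](C)CCC/C(C)=C/[Al](C)C | intermediate
9 | tert-butyl{[(3S,7E)-8-iodo-3,7-dimethyloct-7-en-1-yl]oxy}dimethylsilane | CC(C)(C)[Si](C)(C)OCC[C@@H](C)CCC/C(C)=C/I | intermediate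
10 | 4-(trimethylsilyl)but-3-yn-1-ol | C[Si](C)(C)C#CCCO | starting material
11 | (4-iodobut-1-yn-1-yl)trimethylsilane | C[Si](C)(C)C#CCCI | intermediate
12 | [4-(trimethylsilyl)but-3-yn-1-yl]zinc iodide (not isolated) | C[Si](C)(C)C#CCC[Zn]I | intermediate
13 | tert-butyl{[(3S,7E)-3,7-dimethyl-12-(trimethylsilyl)dodec-7-en-11-yn-1-yl]oxy}dimethylsilane | CC(C)(C)[Si](C)(C)OCC[C@@H](C)CCC/C(C)=C/CCC#C[Si](C)(C)C | intermediate
14 | tert-butyl{[(3S,7E)-3,7-dimethyldodec-7-en-11-yn-1-yl]oxy}dimethylsilane | CC(C)(C)[Si](C)(C)OCC[C@@H](C)CCC/C(C)=C/CCC#C | intermediate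
15 | 3-bromofuran | Brc1ccoc1 | starting material
16 | furan-3-yllithium (not isolated) | [Li]c1ccoc1 | intermediate
17 | 2-(furan-3-yl)ethan-1-ol | OCCc1ccoc1 | intermediate
18 | 3-(2-iodoethyl)furan | ICCc1ccoc1 | intermediate
19 | [(1E,5E,10S)-12-{[tert-butyl(dimethyl)silyl]oxy}-2,6,10-trimethyldodeca-1,5-dien-1-yl]dimethylalumane (not isolated) | CC(C)(C)[Si](C)(C)OCC[C@@H](C)CCC/C(C)=C/CC/C(C)=C/[Al](C)C | intermediate
20 | chloro[(1E,5E,10S)-12-{[tert-butyl(dimethyl)silyl]oxy}-2,6,10-trimethyldodeca-1,5-dien-1-yl]zinc (not isolated) | CC(C)(C)[Si](C)(C)OCC[C@@H](C)CCC/C(C)=C/CC/C(C)=C/[Zn]Cl | intermediate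
21 | tert-butyl{[(3S,7E,11E)-14-(furan-3-yl)-3,7,11-trimethyltetradeca-7,11-dien-1-yl]oxy}dimethylsilane | CC(C)(C)[Si](C)(C)OCC[C@@H](C)CCC/C(C)=C/CC/C(C)=C/CCc1ccoc1 | intermediate
22 | (3S,7E,11E)-14-(furan-3-yl)-3,7,11-trimethyltetradeca-7,11-dien-1-ol | OCC[C@@H](C)CCC/C(C)=C/CC/C(C)=C/CCc1ccoc1 | intermediate
23 | (3S,7E,11E)-14-(furan-3-yl)-3,7,11-trimethyltetradeca-7,11-dienal | O=CC[C@@H](C)CCC/C(C)=C/CC/C(C)=C/CCc1ccoc1 | intermediate
24 | (3S,7E,11E)-14-(furan-3-yl)-3,7,11-trimethyltetradeca-1,7,11-trien-1-yl nonafluorobutane-1-sulfonate (mixed geometry at C1=C2; not isolated) | FC(F)(F)C(F)(F)C(F)(F)C(F)(F)S(=O)(=O)OC=C[C@@H](C)CCC/C(C)=C/CC/C(C)=C/CCc1ccoc1 | intermediate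
25 | 3-[(3E,7E,12S)-4,8,12-trimethyltetradeca-3,7-dien-13-yn-1-yl]furan | C#C[C@@H](C)CCC/C(C)=C/CC/C(C)=C/CCc1ccoc1 | intermediate
26 | lithium (3S,7E,11E)-14-(furan-3-yl)-3,7,11-trimethyltetradeca-7,11-dien-1-yn-1-ide (not isolated) | [Li]C#C[C@@H](C)CCC/C(C)=C/CC/C(C)=C/CCc1ccoc1 | intermediate
27 | 3-[(3E,7E,12S)-14-iodo-4,8,12-trimethyltetradeca-3,7-dien-13-yn-1-yl]furan | IC#C[C@@H](C)CCC/C(C)=C/CC/C(C)=C/CCc1ccoc1 | intermediate
28 | [(1Z,3S,7E,11E)-14-(furan-3-yl)-1-iodo-3,7,11-trimethyltetradeca-1,7,11-trien-1-yl]diisopinocampheylborane (isopinocampheyl groups from (+)-α-pinene; not isolated) | I/C(=C\[C@@H](C)CCC/C(C)=C/CC/C(C)=C/CCc1ccoc1)B([C@@H]1C[C@@H]2C[C@H]([C@H]1C)C2(C)C)[C@@H]1C[C@@H]2C[C@H]([C@H]1C)C2(C)C | intermediate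
29 | diethyl [(1Z,3S,7E,11E)-14-(furan-3-yl)-1-iodo-3,7,11-trimethyltetradeca-1,7,11-trien-1-yl]boronate (not isolated) | CCOB(OCC)/C(I)=C/[C@@H](C)CCC/C(C)=C/CC/C(C)=C/CCc1ccoc1 | intermediate
30 | 2-[(1Z,3S,7E,11E)-14-(furan-3-yl)-1-iodo-3,7,11-trimethyltetradeca-1,7,11-trien-1-yl]-4,4,5,5-tetramethyl-1,3,2-dioxaborolane | CC1(C)OB(OC1(C)C)/C(I)=C/[C@@H](C)CCC/C(C)=C/CC/C(C)=C/CCc1ccoc1 | intermediate
31 | methyl propanoate | CCC(=O)OC | starting material
32 | sodium 3-methoxy-2-methyl-3-oxoprop-1-en-1-olate (not isolated) | [Na+].[O-]C=C(C)C(=O)OC | intermediate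
33 | methyl (2E)-2-methyl-3-{[2-(trimethylsilyl)ethoxy]methoxy}prop-2-enoate | COC(=O)/C(C)=C/OCOCC[Si](C)(C)C | intermediate
34 | methyl (2E)-3-lithio-2-methyl-3-{[2-(trimethylsilyl)ethoxy]methoxy}prop-2-enoate (lithium cis to the ester; not isolated) | COC(=O)/C(C)=C(\[Li])OCOCC[Si](C)(C)C | intermediate
35 | chloro[(1Z)-3-methoxy-2-methyl-3-oxo-1-{[2-(trimethylsilyl)ethoxy]methoxy}prop-1-en-1-yl]zinc (not isolated) | COC(=O)/C(C)=C(\[Zn]Cl)OCOCC[Si](C)(C)C | intermediate
36 | methyl (2E,4Z,6S,10E,14E)-17-(furan-3-yl)-2,6,10,14-tetramethyl-4-(4,4,5,5-tetramethyl-1,3,2-dioxaborolan-2-yl)-3-{[2-(trimethylsilyl)ethoxy]methoxy}heptadeca-2,4,10,14-tetraenoate | COC(=O)/C(C)=C(OCOCC[Si](C)(C)C)\C(B1OC(C)(C)C(C)(C)O1)=C/[C@@H](C)CCC/C(C)=C/CC/C(C)=C/CCc1ccoc1 | intermediate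
37 | potassium salt of acid 38 (not isolated) | [K+].[O-]C(=O)/C(C)=C(OCOCC[Si](C)(C)C)\C(B1OC(C)(C)C(C)(C)O1)=C/[C@@H](C)CCC/C(C)=C/CC/C(C)=C/CCc1ccoc1 | intermediate
38 | (2E,4Z,6S,10E,14E)-17-(furan-3-yl)-2,6,10,14-tetramethyl-4-(4,4,5,5-tetramethyl-1,3,2-dioxaborolan-2-yl)-3-{[2-(trimethylsilyl)ethoxy]methoxy}heptadeca-2,4,10,14-tetraenoic acid | OC(=O)/C(C)=C(OCOCC[Si](C)(C)C)\C(B1OC(C)(C)C(C)(C)O1)=C/[C@@H](C)CCC/C(C)=C/CC/C(C)=C/CCc1ccoc1 | intermediate
39 | (5E)-5-[(2S,6E,10E)-13-(furan-3-yl)-2,6,10-trimethyltrideca-6,10-dien-1-ylidene]-3-methyl-4-{[2-(trimethylsilyl)ethoxy]methoxy}furan-2(5H)-one | C[Si](C)(C)CCOCOC1=C(C)C(=O)O/C1=C/[C@@H](C)CCC/C(C)=C/CC/C(C)=C/CCc1ccoc1 | intermediate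
40 | tetrabutylammonium salt of tetronic acid 41 (not isolated) | CCCC[N+](CCCC)(CCCC)CCCC.[O-]C1=C(C)C(=O)O/C1=C/[C@@H](C)CCC/C(C)=C/CC/C(C)=C/CCc1ccoc1 | intermediate
41 | (5E)-5-[(2S,6E,10E)-13-(furan-3-yl)-2,6,10-trimethyltrideca-6,10-dien-1-ylidene]-4-hydroxy-3-methylfuran-2(5H)-one | OC1=C(C)C(=O)O/C1=C/[C@@H](C)CCC/C(C)=C/CC/C(C)=C/CCc1ccoc1 | intermediate
42 | octadecanoyl chloride (stearoyl chloride) | CCCCCCCCCCCCCCCCCC(=O)Cl | starting material
43 | (2E)-2-[(2S,6E,10E)-13-(furan-3-yl)-2,6,10-trimethyltrideca-6,10-dien-1-ylidene]-4-methyl-5-oxo-2,5-dihydrofuran-3-yl octadecanoate | CCCCCCCCCCCCCCCCCC(=O)OC1=C(C)C(=O)O/C1=C/[C@@H](C)CCC/C(C)=C/CC/C(C)=C/CCc1ccoc1 | target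

**Step count**
Total: 22 steps. Longest linear sequence: 18 steps (1–5, 7, 8, 11–16, 18–22).

**Steps most likely to fail**

Step 20 (proposed new method). The carboxylate may fail to capture the C21–copper intermediate, so that protodeboronation, acetoxylation by acetate or oxidative homocoupling of the alkenylboronate wins and the ring does not close. The fallback uses known chemistry and sets out from 36. Stereoretentive iododeboronation (NaOH, I2, THF, 0 °C) should give methyl (2E,4E,6S,10E,14E)-17-(furan-3-yl)-4-iodo-2,6,10,14-tetramethyl-3-{[2-(trimethylsilyl)ethoxy]methoxy}heptadeca-2,4,10,14-tetraenoate F1, with iodine trans to C18. KOSiMe3 in THF then gives the potassium salt of the corresponding acid F2, which is used as such. A CuI-catalysed intramolecular O-vinylation (CuI, trans-N,N'-dimethylcyclohexane-1,2-diamine, dioxane, 70 °C; Ullmann-type enol lactone formation from a vinyl halide and a carboxylate, with retention) closes the ring and returns to the route at 39.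

Step 18. Transmetalation and reductive elimination between two fully substituted sp2 carbons may be slow, so that the zincated acrylate decomposes on warming or the α-borylalkenylpalladium species loses its geometry. The fallback sets out from 33 and 30. The lithio species 34, made as in step 18, is quenched with Bu3SnCl to give the isolable methyl (2Z)-2-methyl-3-(tributylstannyl)-3-{[2-(trimethylsilyl)ethoxy]methoxy}prop-2-enoate F5. A copper-assisted Stille coupling of this stannane with 30 (Pd2(dba)3, AsPh3, CuI, NMP, 40 °C; no base or fluoride, so the boronate stays inert) returns to the route at 36.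

Step 11. Alkenyl transfer to the alkylpalladium species may be slow, so that β-hydride elimination or base-induced elimination of the iodide to 3-vinylfuran, or methyl transfer from residual methylaluminium, consumes the electrophile. The fallback reverses the polarity of the coupling and sets out from 14 and 18. The enyne 14 is methylaluminated as in step 11 and the alkenylalane 19 is cleaved with iodine to tert-butyl{[(3S,7E,11E)-12-iodo-3,7,11-trimethyldodeca-7,11-dien-1-yl]oxy}dimethylsilane F3. Zinc dust and LiCl in THF convert 18 into [2-(furan-3-yl)ethyl]zinc iodide F4. Negishi coupling of the two with Pd(PPh3)4 in THF returns to the route at 21.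

**Further compounds**
F1 | step 20 | methyl (2E,4E,6S,10E,14E)-17-(furan-3-yl)-4-iodo-2,6,10,14-tetramethyl-3-{[2-(trimethylsilyl)ethoxy]methoxy}heptadeca-2,4,10,14-tetraenoate | COC(=O)/C(C)=C(OCOCC[Si](C)(C)C)\C(I)=C/[C@@H](C)CCC/C(C)=C/CC/C(C)=C/CCc1ccoc1
F2 | step 20 | potassium (2E,4E,6S,10E,14E)-17-(furan-3-yl)-4-iodo-2,6,10,14-tetramethyl-3-{[2-(trimethylsilyl)ethoxy]methoxy}heptadeca-2,4,10,14-tetraenoate | [K+].[O-]C(=O)/C(C)=C(OCOCC[Si](C)(C)C)\C(I)=C/[C@@H](C)CCC/C(C)=C/CC/C(C)=C/CCc1ccoc1
F3 | step 11 | tert-butyl{[(3S,7E,11E)-12-iodo-3,7,11-trimethyldodeca-7,11-dien-1-yl]oxy}dimethylsilane | CC(C)(C)[Si](C)(C)OCC[C@@H](C)CCC/C(C)=C/CC/C(C)=C/I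
F4 | step 11 | [2-(furan-3-yl)ethyl]zinc iodide | I[Zn]CCc1ccoc1
F5 | step 18 | methyl (2Z)-2-methyl-3-(tributylstannyl)-3-{[2-(trimethylsilyl)ethoxy]methoxy}prop-2-enoate | COC(=O)/C(C)=C(\[Sn](CCCC)(CCCC)CCCC)OCOCC[Si](C)(C)C
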